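Count the amounts first: compare what has left as substrate with what shows up as target.

the same everywhere: free catalyst 2.2 mM

| flask | substrate | reagent | remark | time |
|---|---|---|---|---|
| north-east | 1.9 mM | 8.8 mM | run made earlier |  |
| south-east | 18 mM | 8.8 mM | run made earlier |  |
| midnight | 1.5 mM | 8.80 mM |  | 25 min |
| dawn | 3.0 mM | 8.80 mM |  | 25 min |
| noon | 6.0 mM | 8.80 mM |  | 25 min |
| summer | 12 mM | 8.80 mM |  | 25 min |

| run | time / min | target / % | substrate / % |
|---|---|---|---|
| north-east | 1.00 | 0 | 100.0 |
| north-east | 2.00 | 0.4 | 99.7 |
| north-east | 4.00 | 0 | 98.6 |
| north-east | 6.00 | 1.0 | 96.9 |
| north-east | 12.0 | 3.6 | 92.0 |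
| south-east | 1.00 | 0 | 99.9 |
| south-east | 3.00 | 0.1 | 99.2 |
| south-east | 6.00 | 0.4 | 97.5 |
| south-east | 8.00 | 1.1 | 96.6 |
| south-east | 12.0 | 2.8 | 94.3 |

(each reading ± 0.3 percentage points)

- amount of target at the end, in percent of the substrate charged for midnight, dawn, noon, summer, in this order
- the course of these numbers from the first flask to the last (hardly changes / rises all the way / falls all the way / rises, then falls / falls, then rises)

- steps under discussion: reagent + free catalyst <-> catalyst intermediate A; catalyst intermediate A -> catalyst intermediate B; substrate + catalyst intermediate B <-> catalyst intermediate C; catalyst intermediate C <-> catalyst intermediate D; catalyst intermediate D -> free catalyst + target; target -> over-reaction product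
- "hardly changes" means that all values lie within two and a half points (for a concentration: within two and a half percent of the largest)

Reckon two ways. Divide target found by substrate lost at the last reading, 12.0 min: this gives 0.450 in the north-east run and 0.491 in the south-east run, though the south-east charge is ten times the north-east one. Keep their mean, 0.471, and call target found per substrate lost the target share, the usual selectivity.

For the first way, run the substrate line on. Between 6.00 min and 12.0 min the north-east run loses 0.00817 min⁻¹ of its charge, so the line puts its loss by 25 min at 18.6%. Over the same span the south-east run loses 0.00533 min⁻¹, so the line puts its loss at 12.6%. Multiplied by the share, these give 8.76% and 5.95% of target.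

For the second way, ignore substrate and run the target line on over the same span. This gives 9.23% for north-east and 8.00% for south-east.

The two ways agree for north-east and part for south-east. The share way is the one that cheats, because over that span target rose 0.531 per substrate lost in the north-east run and 0.750 in the south-east run, both above the share. As read, the share was still climbing in both runs. Commit to the target line and lend its figures to the new flasks: midnight near 9.23% from the north-east run, summer near 8.00% from the south-east run, the row falling.

The forecast sets 13.5%, 13%, 11.5% and 9.5%, course falls all the way, and ends: “The percentage therefore falls steadily.” Its midnight value stands above mine.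

The flasks give 10.9%, 10.4%, 9.48% and 7.98%, course falls all the way, and the forecast lies within its margins.

    reagent + free catalyst ⇌ catalyst intermediate A (K = 26.3 M⁻¹, k = 22.5 M⁻¹ min⁻¹)
    catalyst intermediate A → catalyst intermediate B (k = 10.7 min⁻¹)
    substrate + catalyst intermediate B ⇌ catalyst intermediate C (K = 3300 M⁻¹, k = 5.84 M⁻¹ min⁻¹)
    catalyst intermediate C ⇌ catalyst intermediate D (K = 0.448, k = 0.265 min⁻¹)
    catalyst intermediate D → free catalyst + target (k = 5.70 min⁻¹)
    target → over-reaction product (k = 0.0473 min⁻¹)

In midnight at 25.0 min, target is made 1.81 times as fast as it is used up, each step taken net, and 5.38% stands as over-reaction product beside 10.9% of target. The target share of midnight has by then reached 0.536, above the carried 0.471. In summer, the carried share times the 14.9% of substrate lost gives 7.03%, and the flask holds 7.98%.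

Readings and results come from a simulation for an exercise.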